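## Retrosynthetic overview

1. Labdane numbering is used: ring A = C1–C5, C10; ring B = C5–C10; lactone C4–C19(=O)–O–C20–C10; epoxide C8–O–C17; side chain C11–C16; β = the face of C20. The given SMILES is read as (4S,5S,6R,8R,9S,10S,13R). The end game removes, in turn, the acetate, the C14=C15 enol ether (selenoxide elimination), the C9–O–C13 tetrahydrofuran (Tsuji–Trost etherification of a vinyl epoxide), the C9–C11 bond (organocerium addition) and the C8 epoxide (Weitz–Scheffer epoxidation), back to a tricyclic C9 ketone.
2. Key disconnection: C2–C3 and C4–C5 together. This removes ring A and the δ-lactone ring, i.e. both three-atom bridges of the 3-oxabicyclo[3.3.1]nonan-2-one (bridgeheads C4 and C10, one-atom bridge C5). It leaves a monocyclic ring-B epoxide with a methacrylate ester on O–C20 and a 2-carboxyethyl arm (C1, C2, CO2H) on C10.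
3. Enabling feature: the C19(=O)–O–C20 lactone is a ready-made ester tether for the C3=C4(C18)–C19 methacrylate unit. In ring B the C4–C5 bond is anti to the C6 oxygen and H5 is syn to C20 (ring A cis-fused, lactone trans-fused to ring B), which is the signature of a C5–C6 β-epoxide opened at C5 with inversion by C4.
4. Ring B (C10 quaternary centre, C5=C6, masked C9 ketone) comes from an auxiliary-controlled Birch reduction–alkylation of a 2-methoxybenzamide; the β-epoxide is delivered by the C20 hydroxyl.
5. Order of ring formation: ring B (from the arene) → ring A and lactone ring together (key step) → C8 spiro-epoxide → tetrahydrofuran → dihydrofuran.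

Key step: step 9

Assumption: the (S)-auxiliary in 3 is taken to steer the alkylation of step 2 to the C10 configuration drawn for 6; if the sense is the opposite one, the (R)-enantiomer of 2 is used and nothing else changes.

## Route

Step 1
Reactants: 1 2-methoxybenzoyl chloride; 2 (S)-2-(methoxymethyl)pyrrolidine
Product: 3 (S)-1-(2-methoxybenzoyl)-2-(methoxymethyl)pyrrolidine
Conditions: Et3N, CH2Cl2, 0 °C → rt
Reagents that add atoms: none
Why: N-acylation of a secondary amine by an acid chloride (Schotten–Baumann type); the auxiliary stereocentre is not touched.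

Step 2
Reactants: 3 benzamide; 4 (3-bromopropoxy)(tert-butyl)diphenylsilane
Product: 6 (S)-pyrrolidine amide of (R)-1-[3-(tert-butyldiphenylsilyloxy)propyl]-2-methoxycyclohexa-2,5-diene-1-carboxylic acid, via potassium enolate 5 (not isolated)
Conditions: K (2.2 equiv), NH3(l)/THF, t-BuOH (1.0 equiv), −78 °C; piperylene; then 4, −78 °C → rt
Reagents that add atoms: none
Why: asymmetric Birch reduction–alkylation, in which the chelated amide enolate 5 should be alkylated at the ipso carbon on the face left open by the methoxymethylpyrrolidine, setting the C10 quaternary centre; excess metal is destroyed before 4 is added so that the silyl phenyl groups are not reduced.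

Step 3
Reactants: 6 Birch product
Product: 7 {1-[3-(tert-butyldiphenylsilyloxy)propyl]-2-methoxycyclohexa-2,5-dien-1-yl}methanol (C20 alcohol, C10 unchanged)
Conditions: LiNH2BH3 (4 equiv, from BH3·NH3 and LiN(i-Pr)2), THF, 0 °C → rt
Reagents that add atoms: none
Why: reduction of a hindered tertiary amide to the primary alcohol with lithium amidotrihydroborate, which should leave the enol ether, the skipped diene and the silyl ether untouched and releases the auxiliary 2.

Step 4
Reactants: 7 dienyl methanol
Product: 8 {6-[3-(tert-butyldiphenylsilyloxy)propyl]-1,4-dioxaspiro[4.5]dec-7-en-6-yl}methanol (C9 dioxolane, C5=C6 retained)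
Conditions: ethane-1,2-diol (5 equiv), PPTS (cat.), CH2Cl2, rt
Reagents that add atoms: ethane-1,2-diol OCCO
Why: acid-catalysed addition of the diol to the enol ether and transketalisation gives the dioxolane without passing through the free β-hydroxy ketone, so retro-aldol loss of C20 is avoided and C9 is masked for the key step.

Step 5
Reactants: 8 homoallylic alcohol
Product: 9 5β,6β-epoxide of 8 (epoxide oxygen syn to the C20 hydroxymethyl group)
Conditions: VO(acac)2 (5 mol %), t-BuOOH (1.5 equiv), CH2Cl2, rt
Reagents that add atoms: tert-butyl hydroperoxide CC(C)(C)OO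
Why: hydroxyl-directed vanadium-catalysed epoxidation of a homoallylic alcohol should deliver oxygen to the C5=C6 face syn to the C20 hydroxymethyl group, which sets C5 and C6.

Step 6
Reactants: 9 epoxy alcohol
Product: 10 methacrylate ester of 9 at O–C20
Conditions: methacryloyl chloride (1.5 equiv), Et3N, DMAP (cat.), CH2Cl2, 0 °C → rt
Reagents that add atoms: methacryloyl chloride CC(=C)C(Cl)=O
Why: DMAP-catalysed O-acylation of the neopentyl primary alcohol installs C3, C4, C18 and C19 on the C20 oxygen.

Step 7
Reactants: 10 silyl ether
Product: 11 primary alcohol (3-hydroxypropyl arm on C10)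
Conditions: Bu4NF (1.2 equiv), AcOH (1.2 equiv), THF, 0 °C → rt
Reagents that add atoms: none
Why: fluoride-mediated silyl ether cleavage, buffered with acetic acid so that the methacrylate and the epoxide are not attacked.

Step 8
Reactants: 11 primary alcohol
Product: 12 carboxylic acid (2-carboxyethyl arm C1–C2–CO2H on C10; methacrylate on O–C20; 5β,6β-epoxide; C9 dioxolane)
Conditions: TEMPO (20 mol %), PhI(OAc)2 (2.5 equiv), MeCN/H2O 1:1, rt
Reagents that add atoms: water O
Why: oxoammonium-mediated oxidation of the primary alcohol through the aldehyde hydrate to the acid under near-neutral conditions that should spare the epoxide, the ketal and the methacrylate.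

Step 9
Reactants: 12 carboxylic acid
Product: 17 tricyclic 6β-hydroxy-19,20-lactone C9 dioxolane (ring A cis-fused to ring B, 5β-H), via cesium carboxylate 13 (not isolated), via primary radical 14 (not isolated), via lactone radical 15 (not isolated), via lactone enolate 16 (not isolated)
Conditions: Cs2CO3 (1.1 equiv), 4CzIPN (2 mol %), degassed DMF (0.005 M), blue LEDs, 30 °C; aq. NH4Cl
Reagents that add atoms: none
Why: Proposed new method: the excited photocatalyst oxidises carboxylate 13, loss of CO2 gives the C2 radical 14, this closes 8-endo-trig onto C3 of the C20-tethered methacrylate to give the tertiary α-ester radical 15, and reduction of 15 by the photocatalyst radical anion gives the cesium enolate 16, whose C4 opens the epoxide at C5. The closest known reaction types are photoredox decarboxylative radical addition–polar cyclisation cascades (Giese addition followed by carbanion ring closure), 8-endo cyclisations of ester-tethered radicals and intramolecular enolate–epoxide alkylations; new is their combination and an epoxide as the terminating electrophile. The eight-membered lactone closes 8-endo-trig and is then bridged by the C4–C5 bond, which forms ring A in a 6-(enolexo)-exo-tet and the δ-lactone ring in a 6-(enolendo)-exo-tet sense. C4 is fixed because the tether holds C19 on the C20 face, C5 is set by SN2 inversion (C4 enters anti to the β-epoxide oxygen, so H5 becomes β), and C6 keeps the oxygen set in step 5. The step needs cyclisation of 14 to beat intermolecular addition and hydrogen abstraction (high dilution, no hydrogen donor, Thorpe–Ingold effect of C10), attack at C5 and not C6 (six- against seven-membered bridge), alkylation before protonation (aprotic medium, cesium counter-ion) and no aldol at C9 (dioxolane).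

Step 10
Reactants: 17 hydroxy lactone ketal
Product: 18 6β-hydroxy-9-oxo-19,20-lactone
Conditions: 1 M aq. HCl, THF, 40 °C
Reagents that add atoms: water O
Why: acid hydrolysis of the dioxolane; the lactone and the secondary alcohol are inert and, with O–C20 acylated, no retro-aldol can follow.

Step 11
Reactants: 18 hydroxy keto lactone
Product: 19 8(17)-methylene ketone
Conditions: (CH2O)n (5 equiv), N-methylanilinium trifluoroacetate (2 equiv), THF, reflux
Reagents that add atoms: formaldehyde C=O
Why: Mannich-type α-methylenation (aminomethylation at C8, the only enolisable position, then β-elimination of the amine) installs C17.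

Step 12
Reactants: 19 exo-methylene ketone
Product: 20 8β,17-epoxy-9-ketone (epoxide oxygen β, C17 α)
Conditions: t-BuOOH (3 equiv), DBU (1.5 equiv), CH2Cl2, 0 °C → rt
Reagents that add atoms: tert-butyl hydroperoxide CC(C)(C)OO
Why: Weitz–Scheffer nucleophilic epoxidation, in which the peroxide adds to C17 and the enolate closes at C8 from the β-face because the α-face is screened by C1, which is axial on ring B; this sets C8.

Step 13
Reactants: 21 4-bromobut-1-yne
Product: 22 5-bromo-3-methylidenepent-1-ene
Conditions: ethene (1 atm), second-generation Grubbs catalyst (5 mol %), CH2Cl2, 40 °C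
Reagents that add atoms: ethene C=C
Why: ethene–alkyne cross enyne metathesis converts the terminal alkyne into a 2-substituted buta-1,3-diene in one step.

Step 14
Reactants: 20 epoxy ketone; 22 dienyl bromide
Product: 24 9α-hydroxy compound carrying the 3-methylidenepent-4-enyl chain (C11–C16) on C9 (C11 β), via Grignard reagent 23 (not isolated)
Conditions: Mg, THF (22 → 23); anhydrous CeCl3 (3.5 equiv), THF, −78 °C; then 20, −78 → −20 °C; aq. NH4Cl
Reagents that add atoms: none
Why: CeCl3-promoted Grignard 1,2-addition to a hindered, non-enolisable ketone; attack along the axial β trajectory, anti to the axial C10–C1 and C8–C17 bonds (Felkin–Anh and steric control), should give the 9α-alcohol, with one equivalent consumed by the 6-hydroxyl and the lactone spared at low temperature.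

Step 15
Reactants: 24 diene diol
Product: 25 13,16-epoxide (2-alkyl-2-vinyloxirane, both C13 epimers)
Conditions: mCPBA (1.05 equiv), NaHCO3, CH2Cl2, −20 → 0 °C
Reagents that add atoms: 3-chloroperoxybenzoic acid OOC(=O)c1cccc(Cl)c1
Why: Prilezhaev epoxidation of the more electron-rich 1,1-disubstituted double bond of the diene; C13 is left unset on purpose because the next step is stereoconvergent.

Step 16
Reactants: 25 vinyl epoxide
Product: 26 9α,13-epoxy (tetrahydrofuran) compound with C13 carrying CH2OH (C16) and vinyl (C14=C15), 13R
Conditions: Pd2(dba)3·CHCl3 (2.5 mol %), trans-N,N′-bis[2-(diphenylphosphino)benzoyl]cyclohexane-1,2-diamine (7.5 mol %; the enantiomer that gives 13R), Et3B (5 mol %), CH2Cl2, rt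
Reagents that add atoms: none
Why: intramolecular Tsuji–Trost allylic etherification, in which the vinyl epoxide ionises to a π-allylpalladium alkoxide whose faces interconvert and the 9-hydroxyl attacks the substituted terminus C13 (5-exo), so the chiral diphosphine should set C13 from both epimers of 25; the ligand enantiomer for 13R is fixed in a first screen.

Step 17
Reactants: 26 hydroxymethyl vinyl tetrahydrofuran
Product: 29 6β-hydroxy spiro-dihydrofuran (deacetyl target), via selenide 27 (not isolated), via selenoxide 28 (not isolated)
Conditions: PhSeCl (1.2 equiv), pyridine, CH2Cl2, −78 → 0 °C; then 30 % aq. H2O2, pyridine, 0 → 40 °C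
Reagents that add atoms: none
Why: 5-endo selenoetherification of the homoallylic C16 alcohol onto the vinyl group (oxygen to C15, selenium to C14), then selenoxide syn-elimination, which can only go toward C15 because C13 is quaternary and so should give the C14=C15 enol ether without acid.

Step 18
Reactants: 29 deacetyl target
Product: 30 target, CNP0173713.1
Conditions: Ac2O (3 equiv), pyridine, DMAP (cat.), CH2Cl2, 0 °C → rt
Reagents that add atoms: acetic anhydride CC(=O)OC(C)=O
Why: DMAP-catalysed acetylation of the only remaining hydroxyl (equatorial 6β-OH) under basic conditions that the enol ether and the spiro-epoxide should tolerate.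

## Compound list

1 | 2-methoxybenzoyl chloride | COc1ccccc1C(Cl)=O | starting material
2 | (S)-2-(methoxymethyl)pyrrolidine | COC[C@@H]1CCCN1 | starting material
3 | (S)-1-(2-methoxybenzoyl)-2-(methoxymethyl)pyrrolidine | COC[C@@H]1CCCN1C(=O)c1ccccc1OC | intermediate
4 | (3-bromopropoxy)(tert-butyl)diphenylsilane | CC(C)(C)[Si](OCCCBr)(c1ccccc1)c1ccccc1 | starting material
5 | potassium amide enolate of 1,4-dihydro-3 | COC[C@@H]1CCCN1C([O-])=C1C=CCC=C1OC.[K+] | intermediate
6 | (S)-pyrrolidine amide of (R)-1-[3-(tert-butyldiphenylsilyloxy)propyl]-2-methoxycyclohexa-2,5-diene-1-carboxylic acid | COC1=CCC=C[C@@]1(CCCO[Si](c2ccccc2)(c2ccccc2)C(C)(C)C)C(=O)N1CCC[C@H]1COC | intermediate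
7 | {1-[3-(tert-butyldiphenylsilyloxy)propyl]-2-methoxycyclohexa-2,5-dien-1-yl}methanol | COC1=CCC=C[C@@]1(CCCO[Si](c2ccccc2)(c2ccccc2)C(C)(C)C)CO | intermediate
8 | {6-[3-(tert-butyldiphenylsilyloxy)propyl]-1,4-dioxaspiro[4.5]dec-7-en-6-yl}methanol | OC[C@]1(CCCO[Si](c2ccccc2)(c2ccccc2)C(C)(C)C)C=CCCC13OCCO3 | intermediate
9 | 5β,6β-epoxide of 8 (syn to CH2OH) | OC[C@]1(CCCO[Si](c2ccccc2)(c2ccccc2)C(C)(C)C)[C@@H]2O[C@@H]2CCC13OCCO3 | intermediate
10 | methacrylate ester of 9 | C=C(C)C(=O)OC[C@]1(CCCO[Si](c2ccccc2)(c2ccccc2)C(C)(C)C)[C@@H]2O[C@@H]2CCC13OCCO3 | intermediate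
11 | primary alcohol from 10 | C=C(C)C(=O)OC[C@]1(CCCO)[C@@H]2O[C@@H]2CCC13OCCO3 | intermediate
12 | epoxy methacrylate carboxylic acid (key-step precursor) | C=C(C)C(=O)OC[C@]1(CCC(=O)O)[C@@H]2O[C@@H]2CCC13OCCO3 | intermediate
13 | cesium carboxylate of 12 | C=C(C)C(=O)OC[C@]1(CCC(=O)[O-])[C@@H]2O[C@@H]2CCC13OCCO3.[Cs+] | intermediate
14 | primary C2 radical | C=C(C)C(=O)OC[C@]1(C[CH2])[C@@H]2O[C@@H]2CCC13OCCO3 | intermediate
15 | eight-membered lactone C4 radical | C[C]1CCC[C@@]2(COC1=O)[C@@H]3O[C@@H]3CCC24OCCO4 | intermediate
16 | cesium enolate of the eight-membered lactone | CC1=C([O-])OC[C@]2(CCC1)[C@@H]3O[C@@H]3CCC24OCCO4.[Cs+] | intermediate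
17 | tricyclic 6β-hydroxy-19,20-lactone, C9 dioxolane | O[C@@H]1CCC2(OCCO2)[C@]23CCC[C@](C)(C(=O)OC2)[C@@H]13 | intermediate
18 | 6β-hydroxy-9-oxo-19,20-lactone | O[C@@H]1CCC(=O)[C@]23CCC[C@](C)(C(=O)OC2)[C@@H]13 | intermediate
19 | 8(17)-methylene-9-ketone | O[C@@H]1CC(=C)C(=O)[C@]23CCC[C@](C)(C(=O)OC2)[C@@H]13 | intermediate
20 | 8β,17-epoxy-9-ketone | O[C@@H]1C[C@@]2(CO2)C(=O)[C@]23CCC[C@](C)(C(=O)OC2)[C@@H]13 | intermediate
21 | 4-bromobut-1-yne | C#CCCBr | starting material
22 | 5-bromo-3-methylidenepent-1-ene | C=CC(=C)CCBr | intermediate
23 | (3-methylidenepent-4-en-1-yl)magnesium bromide | C=CC(=C)CC[Mg]Br | intermediate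
24 | 9α-hydroxy diene | O[C@@H]1C[C@@]2(CO2)[C@](O)(CCC(=C)C=C)[C@]23CCC[C@](C)(C(=O)OC2)[C@@H]13 | intermediate
25 | 13,16-epoxide of 24 (C13 epimers) | O[C@@H]1C[C@@]2(CO2)[C@](O)(CCC4(CO4)C=C)[C@]23CCC[C@](C)(C(=O)OC2)[C@@H]13 | intermediate
26 | 9α,13-epoxy-16-hydroxy-14-ene (13R) | O[C@@H]1C[C@@]2(CO2)[C@]2(CC[C@](CO)(C=C)O2)[C@]23CCC[C@](C)(C(=O)OC2)[C@@H]13 | intermediate
27 | 14-phenylselanyl tetrahydrofuran (C14 epimers) | O[C@@H]1C[C@@]2(CO2)[C@]2(CC[C@]3(C([Se]c4ccccc4)COC3)O2)[C@]23CCC[C@](C)(C(=O)OC2)[C@@H]13 | intermediate
28 | selenoxide of 27 | O[C@@H]1C[C@@]2(CO2)[C@]2(CC[C@]3(C([Se](=O)c4ccccc4)COC3)O2)[C@]23CCC[C@](C)(C(=O)OC2)[C@@H]13 | intermediate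
29 | deacetyl target (6β-alcohol) | O[C@@H]1C[C@@]2(CO2)[C@]2(CC[C@]3(C=COC3)O2)[C@]23CCC[C@](C)(C(=O)OC2)[C@@H]13 | intermediate
30 | CNP0173713.1 | CC(=O)O[C@@H]1C[C@@]2(CO2)[C@]2(CC[C@]3(C=COC3)O2)[C@]23CCC[C@](C)(C(=O)OC2)[C@@H]13 | target

## Summary and risks

Total step count: 18. Longest linear sequence: 17 (steps 1–12 and 14–18; step 13 makes the side-chain bromide).

Steps most likely to fail:

**Step 9 (proposed new method).** The 8-endo radical closure may be too slow, so the C2 radical is lost to intermolecular addition or hydrogen abstraction. The enolate may be protonated before it alkylates. The tether also forces the epoxide to open in the trans-diequatorial (boat-like) mode, against the Fürst–Plattner preference, which may be sluggish. Fallback, known chemistry, forming the two bonds one at a time without the tether: from 9, pivaloylation of the C20 hydroxyl (pivaloyl chloride, pyridine, DMAP) gives the pivalate F1. Bu4NF/AcOH then gives the primary alcohol F2, and TEMPO/PhI(OAc)2 the acid F3. Intermolecular decarboxylative Giese addition of F3 to methyl methacrylate (4CzIPN, Cs2CO3, DMF, blue light, protic work-up) gives the methyl ester F4 and forms C2–C3. KN(SiMe3)2 in THF then closes ring A by intramolecular enolate alkylation at the epoxide (6-exo-tet, trans-diaxial opening, cis-fused decalin), giving the hydroxy ester F5 and forming C4–C5. NaOMe in MeOH removes the pivalate and the C20 alkoxide lactonises onto the C19 ester, returning to 17. Only the C4 epimer with the ester syn to C20 can lactonise, so the C4 selectivity of this route is corrected by separation at that stage.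

**Step 16.** The hindered tertiary 9-hydroxyl may attack the π-allyl slowly or with poor facial control at C13 (mismatched substrate and ligand), or the π-allyl may collapse by elimination. Fallback, a stereospecific instead of a stereoconvergent closure: from 24, hydroxyl-directed epoxidation of the bishomoallylic C13=C16 bond (VO(acac)2, t-BuOOH) should give 25 as mainly one epimer, and PPTS then closes the ring by 5-exo opening at C13 with inversion, returning to 26.

**Step 17.** Selenoxide elimination toward an oxygen-bearing carbon is slow and may be overtaken by decomposition, and chloride released during selenenylation may open the C8 spiro-epoxide. Fallback, ring-closing metathesis to the enol ether: from 26, chemoselective O-vinylation of the primary C16 hydroxyl ([Ir(cod)Cl]2, Na2CO3, vinyl acetate, toluene) gives the vinyl ether F6, and the second-generation Grubbs catalyst closes C14=C15 with loss of ethene, returning to 29.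

Further compounds
F1 | step 9 | C20 pivalate of 9 | CC(C)(C)C(=O)OC[C@]1(CCCO[Si](c2ccccc2)(c2ccccc2)C(C)(C)C)[C@@H]2O[C@@H]2CCC13OCCO3
F2 | step 9 | primary alcohol from F1 | CC(C)(C)C(=O)OC[C@]1(CCCO)[C@@H]2O[C@@H]2CCC13OCCO3
F3 | step 9 | carboxylic acid from F2 | CC(C)(C)C(=O)OC[C@]1(CCC(=O)O)[C@@H]2O[C@@H]2CCC13OCCO3
F4 | step 9 | Giese adduct with methyl methacrylate (C4 epimers) | CC(C)(C)C(=O)OC[C@]1(CCCC(C)C(=O)OC)[C@@H]2O[C@@H]2CCC13OCCO3
F5 | step 9 | cis-decalin 6β-hydroxy methyl ester, C20 pivalate | O[C@@H]1CCC2(OCCO2)[C@@]3(COC(=O)C(C)(C)C)CCC[C@](C)(C(=O)OC)[C@@H]13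
F0 | step 16 | none | none
F6 | step 17 | C16 vinyl ether of 26 | O[C@@H]1C[C@@]2(CO2)[C@]2(CC[C@](COC=C)(C=C)O2)[C@]23CCC[C@](C)(C(=O)OC2)[C@@H]13
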